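The numbers in the tables are calculated from invented constants; the scatter is artificial.

In the first instants of Monday's run E went fast: by 0.500 d it read 31.4 %, beside 12.7 % of L and 16.0 % of Z, and these together already fell short of the charge, so E was passing into L, into Z and into something unseen.

in all of them: E 0.10 M

| run | X | remark | time |
|---|---|---|---|
| Monday's | 0.042 M | run made earlier |  |
| Wednesday's | 0.066 M | run made earlier |  |
| flask | 0.0300 M |  | 12 d |

| run | time / d | L / % | Z / % | E / % |
|---|---|---|---|---|
| Monday's | 0.500 | 12.7 | 16.0 | 31.4 |
| Monday's | 1.25 | 11.2 | 18.4 | 23.5 |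
| Monday's | 2.50 | 8.1 | 15.7 | 22.8 |
| Monday's | 4.00 | 8.5 | 15.1 | 22.2 |
| Monday's | 6.00 | 11.0 | 13.7 | 23.2 |
| Monday's | 8.00 | 10.8 | 16.0 | 21.8 |
| Wednesday's | 0.500 | 10.4 | 17.6 | 26.1 |
| Wednesday's | 1.25 | 9.4 | 15.8 | 20.1 |
| Wednesday's | 2.50 | 7.3 | 11.0 | 14.4 |
| Wednesday's | 4.00 | 7.0 | 8.6 | 14.8 |
| Wednesday's | 6.00 | 5.2 | 7.6 | 14.5 |
| Wednesday's | 8.00 | 3.5 | 8.0 | 13.8 |

(scatter of a reading: 1 percentage point)

- the analysis behind the earlier runs scatters by 1 percentage point, standard deviation
- a reading or a percentage of L counts all its forms, free or not
- the reaction counts as stopped when no species that holds the E changes by six tenths of a point or more over the second half of the time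
- a reading of E is of its free form alone

* which holds at 12 d: what has brought the reaction to rest, or that it has not come to rest (forward and back rates have come level / all of E has reacted / it is still moving)
* L at 12 d, in percent of the E charged
* Z at 12 d, in percent of the E charged

In the middle of Monday's run, from 2.50 d, E read steady within the scatter of 1 percentage point, so from there the readings showed no loss of E beyond that scatter. At the last readings the missing part stood at 51.4 % in Monday's run and 74.7 % in Wednesday's. Raising X by 24.0 % of the E charge had widened it by 23 points, which reads as one E lost per X.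

X is then the limiting reagent in this flask, since cX stands below cE. So I reckoned 70.0 % of the E charge in this flask to lie beyond the reach of X: this is the free share, one minus cX/cE at the charge.

Monday's free share was 58.0 %. Over its 3 last readings, Z per free share came to 0.257, against 0.237 in Wednesday's run, and L came to 0.174 in Monday's run. For this flask I reckoned Z 18.0 % and L 12.2 %, at rest by 12 d, with forward and back rates level.

The forecast, “the flask should settle sooner and more flatly”, said forward and back rates have come level, with L 13.5 % and Z 19 %, both above my figures.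

The flask gave forward and back rates have come level, with L 11.1 % and Z 17.7 %.

    E ⇌ L (K = 0.400, k = 0.0760 h⁻¹)
    L ⇌ J (K = 0.840, k = 0.0980 h⁻¹)
    J ⇌ Z (K = 2.00, k = 0.140 h⁻¹)
    E + X → G (k = 1.40 M⁻¹ h⁻¹)
    E + L ⇌ Q, settled at all times (K = 2.10 M⁻¹)
    E ⇌ D (K = 0.200, k = 0.540 h⁻¹)
    Z ⇌ E (k = 0.0910 h⁻¹)

This flask had a free share of 70.0 % and held 30.0 % of G at 12.0 d. A neighbouring flask charged with 0.051 M of X has a free share of 49.0 %, so Monday's ratios give it Z 12.6 % and L 8.53 %. At 12.0 d that neighbour held Z 12.5 %, L 7.72 % and G 51.0 %, with 0.0257 % of its own charge of X remaining.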